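## Analysis of the target

The target is made of two monocyclic units joined by one methylene carbon. Ring A is a 6-ethyl-4-hydroxy-5-methyl-2H-pyran-2-one substituted at C3. Ring B is a benzene ring that carries, in order, the CH2 link (C1'), OH (C2'), the 2-methylbutanoyl group (C3'), OH (C4'), H (C5') and OMe (C6'); these primed locants are kept for all intermediates below. There is one stereocenter, C2 of the acyl chain, with (R) configuration. Nothing else in the molecule can control it, so it must come from an enantiopure building block and then survive every later step. It lies α to an aryl ketone and can be lost by enolisation, or by any acyl transfer that passes through a ketene or a long-lived acylium ion. The other sensitive parts are the 4-hydroxypyranone (a vinylogous carboxylic acid, nucleophilic at O4 and C3, a diene and a lactone) and the very electron-rich ring B. The difficulty is regiochemical: ring B has three oxygens of one kind, of which one is a methyl ether and two are free phenols, and the acyl group must sit on C3' although C5' is also flanked by two oxygens. The plan rests on the run C2'(O)–C3'(C=O)–C4'(OH)–C5'(H). This is the pattern expected when an aryne across C3'–C4', polarised by an alkoxy group on C2', takes up a carboxylic acid.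

## Retrosynthetic reasoning

Target 24 is traced back to its dibenzyl ether 23 by cutting the two O–CH2Ph bonds, at C2'–O and at the pyranone O4. Both hydroxyls would add to an aryne or protonate its adducts, so they must be masked in the step before. Benzyl is chosen because it leaves by neutral hydrogenolysis, which touches neither the methyl ether nor the α-stereocenter.

In 23 the C4'–O bond and the C3'–C(acyl) bond are cut together. This leads to the 2-silylaryl triflate 19 and the free acid 20. The cut is made here because one operation then places the phenol oxygen and the ketone on neighbouring carbons in a fixed sense, and the acyl donor is the acid itself. The forward step has to release the aryne 21 from 19 with fluoride, bring the carboxylate oxygen to C4' and not to C3', and let the C3' carbanion of 22 capture the acyl group before it is protonated.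

The two benzyl ethers of 19 are cut to give the diol 18. They are put on late because the preceding bond formations need the free C2' phenol and the free, C3-nucleophilic hydroxypyranone.

The pyranone C3–CH2 bond of 18 is cut to give the phenolic Mannich base 11 and the pyranone 16. Ring B carries a triflate here and is a poor nucleophile, while 16 is a good carbon nucleophile. The bridge carbon is therefore made electrophilic on the ring B side, as the quinone methide 17.

The C1'–CH2 bond of 11 is cut to give the phenol 10. This is the regiochemical hinge of the preparation: the bridge must stand next to the oxygen that will be benzylated and away from the triflate oxygen. A free phenol at C2' directs an iminium electrophile to its only open ortho carbon, C1'.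

In 10 the C3'–Si bond and the triflate S–O bond are cut, through the bis-silyl ether 6, to the symmetric bromoresorcinol 5. After bromine–lithium exchange one silyl group moves from oxygen to C3' and frees exactly one phenolate, 8. The two equivalent oxygens of 5 are thus told apart without a statistical step.

The C–Br bond of 5 is cut back through 4 and 2 to 5-methoxyresorcinol 1. Electrophilic bromination of 1 cannot be relied on to choose the carbon between the hydroxyls over the two carbons next to the methoxy group. The bromine is therefore delivered by lithiation between two chelating acetal ethers in 2.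

Pyranone 16 is opened at the lactone O1–C2 bond to the diketo ester 15. This is cut at the bond that becomes C5–C6 into the keto ester 12 and the N-methoxy-N-methylamide 13.

## Alternatives that were turned down

Alternative 1: Ring A is taken apart last, at C4–C5 and O1–C2. Ring B with its acyl group is delivered as the malonyl dichloride A1, and the last three carbons as the silyl enol ether A2.
- Forward step: A2 is C-acylated by one acid chloride and its oxygen closes onto the second, a formal [3+3] annulation that should give A3, one hydrogenolysis from 24.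
- For it: ring A appears with a free 4-OH, needs no protection, and never meets an organolithium, fluoride or an aryne. On this point it is cleaner than the chosen plan.
- Against it: the bonds formed are the easy ones. A1 must already hold the (R)-acyl group at C3', so the central problem of ring B is only moved into the synthesis of A1.
- A1 is also fragile. Its acid chloride carbon lies five atoms from the C2' benzyloxy oxygen, so six-ring lactonisation with loss of the benzyl group is within reach. Making and using a malonyl dichloride also releases strong acid next to an enolisable stereocenter.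
- Step economy is no better, because ring B must first be fully built and homologated.
- Comparison: the chosen route spends more on protecting ring A, but uses its key step on the bonds that are hard.

Alternative 2: Ring B is built by benzannulation from the cyclobutenone A4 and the ynol ether A5. The C2'–C1' bond and the C6'–C5' bond are formed.
- Forward step: on heating, A4 opens to a vinylketene that adds to the alkyne. Ring opening of the new cyclobutenone and six-electron closure should give the phenol A6.
- For it: the three oxygens of ring B differ from the start (OH from the ketene carbon, OMe from the alkyne, OBn from A4). The chosen route needs five steps of directed metalation and silyl shift to reach the same point, so here the alternative is stronger. The step is also neutral.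
- Against it: in A6, C3' still bears hydrogen. The acyl group would have to come afterwards by an ortho-acylation or Fries-type shift. That step must tell C3' from C5' and use an α-branched chiral acyl donor under acidic conditions that endanger the benzyl ethers and the stereocenter.
- A5 is a 1-methoxyalkyne, hydrolytically labile and laborious to make. A4 is a vinylogous ester and should open less readily than simple cyclobutenones, so long heating of a pyranone diene beside an alkyne is implied.
- Comparison: the chosen plan accepts a longer preparation of ring B but installs C3'–acyl and C4'–OH together, with fixed regiochemistry and from the free acid.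

Alternative 3: Ring A is again formed last, at C3–C4 and O1–C2. The partners are the dioxinone A7 and A8, the silyl ketene acetal of a 3,4-dihydrocoumarin whose ring oxygen is the C2' oxygen and whose C4 is the future bridge.
- Forward step: thermolysis of A7 releases an acylketene that adds as an oxadiene to A8. Collapse of the adduct with loss of the aryloxide should give A9, with the C2' phenol unveiled and one benzyl ether left.
- For it: no quinone methide coupling is needed, the lactone protects C2'–OH and supplies C2 and C3 of ring A, and the end-game is a single hydrogenolysis. In convergence and atom economy it is ahead of the chosen plan.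
- Against it: A8 must be made by deprotonating a lactone with a strong amide base in a molecule whose aryl ketone has an α-hydrogen of similar acidity at the stereocenter. Either the wrong enolate forms or the configuration is lost.
- As in alternative 1, the acyl group must already be at C3', so the regiochemical problem is untouched. The adduct must also expel aryloxide and not silanolate, which is not assured.
- Comparison: the chosen route keeps strong base away from the stereocenter. The acid enters in the penultimate step under fluoride and afterwards sees only hydrogenolysis.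

Key step: step 11

Assumption: (R)-2-methylbutanoic acid (20) is taken to be purchasable in enantiopure form, and the silyl ether 6 is carried into step 5 without purification.

## Route

Step 1
Reactants: 1 5-methoxybenzene-1,3-diol
Product: 2 1-methoxy-3,5-bis(methoxymethoxy)benzene
Conditions: NaH, MOMCl, DMF, 0 °C to rt
Reagents that add atoms: chloromethyl methyl ether, COCCl
Why: Williamson-type O-alkylation of both phenolates with the reactive chloromethyl ether; the acetal ethers are installed because they are strong chelating directors for the next step.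

Step 2
Reactants: 2 1-methoxy-3,5-bis(methoxymethoxy)benzene
Product: 4 2-bromo-5-methoxy-1,3-bis(methoxymethoxy)benzene, via aryllithium 3 (not isolated)
Conditions: n-BuLi, THF, 0 °C; then BrCCl2CCl2Br, −78 °C to rt
Reagents that add atoms: 1,2-dibromo-1,1,2,2-tetrachloroethane, BrC(Cl)(Cl)C(Cl)(Cl)Br
Why: Directed ortho-metalation: the carbon between the two OCH2OCH3 groups has two chelating neighbours and should be deprotonated in preference to the carbons next to the weaker methoxy director; aryllithium 3 is then brominated by the positive-bromine donor.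

Step 3
Reactants: 4 2-bromo-5-methoxy-1,3-bis(methoxymethoxy)benzene
Product: 5 2-bromo-5-methoxybenzene-1,3-diol
Conditions: HCl, MeOH, 50 °C
Reagents that add atoms: none
Why: Acid-catalysed acetal exchange with methanol removes both methoxymethyl groups; the aryl bromide and the methyl ether are inert.

Step 4
Reactants: 5 2-bromo-5-methoxybenzene-1,3-diol
Product: 6 [(2-bromo-5-methoxy-1,3-phenylene)bis(oxy)]bis(trimethylsilane)
Conditions: HMDS, THF, 70 °C; evaporation
Reagents that add atoms: hexamethyldisilazane, C[Si](C)(C)N[Si](C)(C)C
Why: O-silylation of both phenols with the disilazane, whose only by-product is volatile, so the moisture-sensitive bis-silyl ether can be used crude.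

Step 5
Reactants: 6 [(2-bromo-5-methoxy-1,3-phenylene)bis(oxy)]bis(trimethylsilane)
Product: 10 3-hydroxy-5-methoxy-2-(trimethylsilyl)phenyl trifluoromethanesulfonate, via aryllithium 7 (not isolated), via lithium phenolate 8 (not isolated), via O-silyl triflate 9 (not isolated)
Conditions: n-BuLi, THF, −78 °C; Tf2O, −78 to 0 °C; then aq. citric acid, THF, rt
Reagents that add atoms: trifluoromethanesulfonic anhydride, O=S(=O)(OS(=O)(=O)C(F)(F)F)C(F)(F)F
Why: Bromine–lithium exchange gives 7, and a retro-Brook 1,3 O-to-C silyl shift places silicon on C3' and frees one phenolate (8) while the other oxygen stays silylated, so only one oxygen is triflated (9); the labile aryl O–SiMe3 bond is hydrolysed on work-up and the C–Si bond is kept.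

Step 6
Reactants: 10 3-hydroxy-5-methoxy-2-(trimethylsilyl)phenyl trifluoromethanesulfonate
Product: 11 4-[(dimethylamino)methyl]-3-hydroxy-5-methoxy-2-(trimethylsilyl)phenyl trifluoromethanesulfonate
Conditions: CH2=NMe2+ I−, Et3N, CH2Cl2, 0 °C to rt
Reagents that add atoms: N,N-dimethylmethyleneiminium iodide, C=[N+](C)C.[I-]
Why: Phenol Mannich aminomethylation with a preformed iminium salt; the hydrogen-bonded phenol should deliver the electrophile to its only free ortho carbon C1', while C5' lies between the methoxy group and the withdrawing, bulky triflate and the silylated carbon is shielded.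

Step 7
Reactants: 12 methyl 3-oxopentanoate; 13 N-methoxy-N-methylpropanamide
Product: 15 methyl 4-methyl-3,5-dioxoheptanoate, via dianion 14 (not isolated)
Conditions: NaH, THF, 0 °C; n-BuLi, 0 °C; 13, −78 to 0 °C; aq. HCl
Reagents that add atoms: none
Why: γ-Acylation of a β-keto ester dianion: the more basic terminal carbanion of 14 attacks the N-methoxy-N-methylamide, whose chelated tetrahedral adduct survives until work-up and so prevents over-addition and quenching of the dianion by the product.

Step 8
Reactants: 15 methyl 4-methyl-3,5-dioxoheptanoate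
Product: 16 6-ethyl-4-hydroxy-5-methyl-2H-pyran-2-one
Conditions: DBU, toluene, reflux; then aq. HCl
Reagents that add atoms: none
Why: Base-mediated lactonisation: the enolate oxygen of the C5 ketone attacks the ester carbonyl and methanol is lost, giving the 4-hydroxy-2-pyranone in its stable enol form.

Step 9
Reactants: 11 4-[(dimethylamino)methyl]-3-hydroxy-5-methoxy-2-(trimethylsilyl)phenyl trifluoromethanesulfonate; 16 6-ethyl-4-hydroxy-5-methyl-2H-pyran-2-one
Product: 18 4-[(6-ethyl-4-hydroxy-5-methyl-2-oxo-2H-pyran-3-yl)methyl]-3-hydroxy-5-methoxy-2-(trimethylsilyl)phenyl trifluoromethanesulfonate, via ortho-quinone methide 17 (not isolated)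
Conditions: 16 (2 equiv), toluene, 110 °C
Reagents that add atoms: none
Why: The acidic pyranone protonates the benzylic amine, and thermal loss of dimethylamine gives the ortho-quinone methide 17; Michael addition of pyranone C3 restores the aromatic ring, and any O-adduct can revert and funnel to the C-adduct.

Step 10
Reactants: 18 4-[(6-ethyl-4-hydroxy-5-methyl-2-oxo-2H-pyran-3-yl)methyl]-3-hydroxy-5-methoxy-2-(trimethylsilyl)phenyl trifluoromethanesulfonate
Product: 19 3-(benzyloxy)-4-{[4-(benzyloxy)-6-ethyl-5-methyl-2-oxo-2H-pyran-3-yl]methyl}-5-methoxy-2-(trimethylsilyl)phenyl trifluoromethanesulfonate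
Conditions: BnOH, PPh3, DIAD (3 equiv each), THF, 0 to 40 °C
Reagents that add atoms: benzyl alcohol, OCc1ccccc1
Why: Double Mitsunobu etherification of the two acidic hydroxyls (pyranone 4-OH and phenol); the neutral conditions favour O4- over C3-benzylation of the pyranone and avoid a free phenoxide standing next to the silyl group and the triflate.

Step 11
Reactants: 19 3-(benzyloxy)-4-{[4-(benzyloxy)-6-ethyl-5-methyl-2-oxo-2H-pyran-3-yl]methyl}-5-methoxy-2-(trimethylsilyl)phenyl trifluoromethanesulfonate; 20 (2R)-2-methylbutanoic acid
Product: 23 4-(benzyloxy)-3-{[2-(benzyloxy)-4-hydroxy-6-methoxy-3-[(2R)-2-methylbutanoyl]phenyl]methyl}-6-ethyl-5-methyl-2H-pyran-2-one, via aryne 21 (not isolated), via aryl carbanion ester 22 (not isolated)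
Conditions: 20 (1.5 equiv), CsF (4 equiv), THF, 125 °C, sealed tube
Reagents that add atoms: none
Why: Fluoride attacks silicon in 19 and triflate leaves, giving the aryne 21 across C3'–C4'. The carboxylate of 20, formed with CsF, adds through oxygen to C4' and leaves the carbanion on C3' (22). This carbanion attacks the neighbouring ester carbonyl through a four-membered transition state, and the resulting alkoxide opens at the acyl C–O bond to the ketone on C3' and the phenoxide on C4'. The closest known reaction type is the fluoride-induced formal insertion of arynes from 2-silylaryl triflates into the C–O bond of carboxylic acids, which gives ortho-hydroxyaryl ketones. No ring is closed and no stereocenter is created; the (R) center comes in with 20, never passes through a ketene or acylium ion, and ends next to a phenoxide whose charge disfavours enolisation. The step needs regiocontrol on an unsymmetrical aryne: the C2' benzyloxy group distorts the triple bond and stabilises negative charge on C3' inductively, and C4' has only C5'–H beside it, so oxygen should add at C4'; the C6' methoxy group is remote and its small opposing effect should not override this. The step also needs acyl capture to beat protonation of C3', which is helped by hot THF, sparingly soluble CsF and only a small excess of acid. Both other acidic sites are benzylated so that neither can add to the aryne.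

Step 12
Reactants: 23 4-(benzyloxy)-3-{[2-(benzyloxy)-4-hydroxy-6-methoxy-3-[(2R)-2-methylbutanoyl]phenyl]methyl}-6-ethyl-5-methyl-2H-pyran-2-one
Product: 24 3-({2,4-dihydroxy-6-methoxy-3-[(2R)-2-methylbutanoyl]phenyl}methyl)-6-ethyl-4-hydroxy-5-methyl-2H-pyran-2-one
Conditions: H2 (1 atm), 10% Pd/C, EtOAc, rt
Reagents that add atoms: none
Why: Hydrogenolysis of the aryl benzyl ether and the vinylogous benzyl ester over palladium on carbon under neutral conditions; the fully substituted pyranone and the hindered, hydrogen-bonded aryl ketone should not be reduced, and no acid or base reaches the α-stereocenter.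

## Compound list

1 | 5-methoxybenzene-1,3-diol | COc1cc(O)cc(O)c1 | starting material
2 | 1-methoxy-3,5-bis(methoxymethoxy)benzene | COCOc1cc(OC)cc(OCOC)c1 | intermediate
3 | [4-methoxy-2,6-bis(methoxymethoxy)phenyl]lithium | [Li]c1c(OCOC)cc(OC)cc1OCOC | intermediate
4 | 2-bromo-5-methoxy-1,3-bis(methoxymethoxy)benzene | COCOc1cc(OC)cc(OCOC)c1Br | intermediate
5 | 2-bromo-5-methoxybenzene-1,3-diol | COc1cc(O)c(Br)c(O)c1 | intermediate
6 | [(2-bromo-5-methoxy-1,3-phenylene)bis(oxy)]bis(trimethylsilane) | COc1cc(O[Si](C)(C)C)c(Br)c(O[Si](C)(C)C)c1 | intermediate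
7 | {4-methoxy-2,6-bis[(trimethylsilyl)oxy]phenyl}lithium | COc1cc(O[Si](C)(C)C)c([Li])c(O[Si](C)(C)C)c1 | intermediate
8 | lithium 5-methoxy-2-(trimethylsilyl)-3-[(trimethylsilyl)oxy]phenolate | [Li+].[O-]c1cc(OC)cc(O[Si](C)(C)C)c1[Si](C)(C)C | intermediate
9 | 5-methoxy-2-(trimethylsilyl)-3-[(trimethylsilyl)oxy]phenyl trifluoromethanesulfonate | COc1cc(O[Si](C)(C)C)c([Si](C)(C)C)c(OS(=O)(=O)C(F)(F)F)c1 | intermediate
10 | 3-hydroxy-5-methoxy-2-(trimethylsilyl)phenyl trifluoromethanesulfonate | COc1cc(O)c([Si](C)(C)C)c(OS(=O)(=O)C(F)(F)F)c1 | intermediate
11 | 4-[(dimethylamino)methyl]-3-hydroxy-5-methoxy-2-(trimethylsilyl)phenyl trifluoromethanesulfonate | COc1cc(OS(=O)(=O)C(F)(F)F)c([Si](C)(C)C)c(O)c1CN(C)C | intermediate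
12 | methyl 3-oxopentanoate | CCC(=O)CC(=O)OC | starting material
13 | N-methoxy-N-methylpropanamide | CCC(=O)N(C)OC | starting material
14 | lithium sodium 1-methoxypenta-1,3-diene-1,3-bis(olate) (dianion of 12) | CC=C(O[Li])C=C(O[Na])OC | intermediate
15 | methyl 4-methyl-3,5-dioxoheptanoate | CCC(=O)C(C)C(=O)CC(=O)OC | intermediate
16 | 6-ethyl-4-hydroxy-5-methyl-2H-pyran-2-one | CCc1oc(=O)cc(O)c1C | intermediate
17 | 5-methoxy-4-methylidene-3-oxo-2-(trimethylsilyl)cyclohexa-1,5-dien-1-yl trifluoromethanesulfonate | C=C1C(=O)C([Si](C)(C)C)=C(OS(=O)(=O)C(F)(F)F)C=C1OC | intermediate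
18 | 4-[(6-ethyl-4-hydroxy-5-methyl-2-oxo-2H-pyran-3-yl)methyl]-3-hydroxy-5-methoxy-2-(trimethylsilyl)phenyl trifluoromethanesulfonate | CCc1oc(=O)c(Cc2c(OC)cc(OS(=O)(=O)C(F)(F)F)c([Si](C)(C)C)c2O)c(O)c1C | intermediate
19 | 3-(benzyloxy)-4-{[4-(benzyloxy)-6-ethyl-5-methyl-2-oxo-2H-pyran-3-yl]methyl}-5-methoxy-2-(trimethylsilyl)phenyl trifluoromethanesulfonate | CCc1oc(=O)c(Cc2c(OC)cc(OS(=O)(=O)C(F)(F)F)c([Si](C)(C)C)c2OCc2ccccc2)c(OCc2ccccc2)c1C | intermediate
20 | (2R)-2-methylbutanoic acid | OC(=O)[C@H](C)CC | starting material
21 | 4-(benzyloxy)-3-{[2-(benzyloxy)-6-methoxy-3,4-didehydrophenyl]methyl}-6-ethyl-5-methyl-2H-pyran-2-one (aryne) | CCc1oc(=O)c(CC2=C(OCc3ccccc3)C#CC=C2OC)c(OCc2ccccc2)c1C | intermediate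
22 | cesium 2-(benzyloxy)-3-{[4-(benzyloxy)-6-ethyl-5-methyl-2-oxo-2H-pyran-3-yl]methyl}-4-methoxy-6-{[(2R)-2-methylbutanoyl]oxy}benzen-1-ide | [Cs+].CCc1oc(=O)c(Cc2c(OC)cc(OC(=O)[C@H](C)CC)[c-]c2OCc2ccccc2)c(OCc2ccccc2)c1C | intermediate
23 | 4-(benzyloxy)-3-{[2-(benzyloxy)-4-hydroxy-6-methoxy-3-[(2R)-2-methylbutanoyl]phenyl]methyl}-6-ethyl-5-methyl-2H-pyran-2-one | CCc1oc(=O)c(Cc2c(OC)cc(O)c(C(=O)[C@H](C)CC)c2OCc2ccccc2)c(OCc2ccccc2)c1C | intermediate
24 | 3-({2,4-dihydroxy-6-methoxy-3-[(2R)-2-methylbutanoyl]phenyl}methyl)-6-ethyl-4-hydroxy-5-methyl-2H-pyran-2-one | CCc1oc(=O)c(Cc2c(OC)cc(O)c(C(=O)[C@H](C)CC)c2O)c(O)c1C | target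

## Step count and least certain steps

Total: 12 steps. The longest linear sequence is 10 steps (steps 1–6 and 9–12, from 1 to 24). The two-step branch to pyranone 16 (steps 7 and 8) joins at step 9.

Step 11 (key step). The most likely failure is protonation of the C3' carbanion of 22 before it reaches the ester carbonyl, so that the aryne undergoes only O-arylation and the acyl group stays on oxygen. At 125 °C the benzyl group on the pyranone oxygen, a vinylogous benzyl ester, may also be transferred to carboxylate or fluoride. The product phenoxide may add to a second aryne, and the aryne may undergo cycloaddition with the pyranone diene of another molecule. The fallback avoids the aryne and sets out from 5. Both phenols are esterified with 20 (DCC, DMAP, CH2Cl2) to give 2-bromo-5-methoxy-1,3-phenylene bis[(2R)-2-methylbutanoate] F1. Bromine–lithium exchange (t-BuLi, THF/Et2O, −100 °C) then triggers an anionic Fries-type O-to-C acyl shift onto the former bromine carbon and should give 3-hydroxy-5-methoxy-2-[(2R)-2-methylbutanoyl]phenyl (2R)-2-methylbutanoate F2. Brief methanolysis of the remaining ester (K2CO3, MeOH, 0 °C) gives (2R)-1-(2,6-dihydroxy-4-methoxyphenyl)-2-methylbutan-1-one F3, whose two free ring carbons are equivalent. Pyranone 16 is aminomethylated with CH2=NMe2+ I− and heated with F3; this Mannich-type methylene bridging comes back to the route at 24.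

Step 6. The iminium ion may attack C5' (para to the hydroxyl) or the silylated carbon with loss of silicon, giving the wrong regiochemistry or a desilylated ring. The fallback uses a boron template that can only reach the ortho carbon. Phenol 10 is heated with PhB(OH)2 and paraformaldehyde (cat. propanoic acid, toluene, reflux, water removal) to give 5-methoxy-2-phenyl-8-(trimethylsilyl)-4H-1,3,2-benzodioxaborinin-7-yl trifluoromethanesulfonate F4. Exchange with propane-1,3-diol releases 3-hydroxy-4-(hydroxymethyl)-5-methoxy-2-(trimethylsilyl)phenyl trifluoromethanesulfonate F5. This salicyl alcohol is heated with 16 (toluene, 110 °C, cat. AcOH) so that the same quinone methide 17 forms by loss of water, and the route is rejoined at 18.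

Step 9. Loss of dimethylamine may be too slow at a temperature the silyl triflate tolerates, and the quinone methide may oligomerise or add the pyranone through oxygen. The fallback makes the same C–C bond by reductive Knoevenagel alkylation and sets out from 10. Ortho-formylation (MgCl2, Et3N, paraformaldehyde, MeCN, reflux) gives 4-formyl-3-hydroxy-5-methoxy-2-(trimethylsilyl)phenyl trifluoromethanesulfonate F6. Mitsunobu benzylation of its acidic phenol gives 3-(benzyloxy)-4-formyl-5-methoxy-2-(trimethylsilyl)phenyl trifluoromethanesulfonate F7. Condensation with 16 in the presence of Hantzsch ester and catalytic L-proline (CH2Cl2, rt) reduces the arylidene as it forms and gives 3-(benzyloxy)-4-[(6-ethyl-4-hydroxy-5-methyl-2-oxo-2H-pyran-3-yl)methyl]-5-methoxy-2-(trimethylsilyl)phenyl trifluoromethanesulfonate F8. One further Mitsunobu benzylation of the pyranone hydroxyl comes back at 19.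

Step 10. Etherification of the crowded C2' phenol, which sits between SiMe3 and the benzylic CH2, may stay incomplete. The pyranone may be alkylated at the lactone oxygen. If phenoxide builds up, it may attack the neighbouring silicon and expel the triflate, destroying the aryne precursor before the key step. The fallback keeps the C4' oxygen as an allyl ether until both benzyl groups are on, and installs the triflate last.
- It sets out from 6. After n-BuLi (THF, −78 °C) the phenolate 8 is alkylated with allyl bromide (DMPU, to rt), and mild acidic work-up gives 5-methoxy-3-(prop-2-en-1-yloxy)-2-(trimethylsilyl)phenol F9.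
- Aminomethylation as in step 6 gives 2-[(dimethylamino)methyl]-3-methoxy-5-(prop-2-en-1-yloxy)-6-(trimethylsilyl)phenol F10.
- Heating with 16 as in step 9 gives 6-ethyl-4-hydroxy-3-{[2-hydroxy-6-methoxy-4-(prop-2-en-1-yloxy)-3-(trimethylsilyl)phenyl]methyl}-5-methyl-2H-pyran-2-one F11.
- Benzylation of both hydroxyls (Mitsunobu, or BnBr/K2CO3, which is harmless without a triflate) gives 4-(benzyloxy)-3-{[2-(benzyloxy)-6-methoxy-4-(prop-2-en-1-yloxy)-3-(trimethylsilyl)phenyl]methyl}-6-ethyl-5-methyl-2H-pyran-2-one F12.
- Deallylation (Pd(PPh3)4, morpholine, THF) gives 4-(benzyloxy)-3-{[2-(benzyloxy)-4-hydroxy-6-methoxy-3-(trimethylsilyl)phenyl]methyl}-6-ethyl-5-methyl-2H-pyran-2-one F13.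
- Triflation (Tf2O, pyridine, CH2Cl2, 0 °C) comes back at 19.

## Further compounds

F1 | step 11 | 2-bromo-5-methoxy-1,3-phenylene bis[(2R)-2-methylbutanoate] | COc1cc(OC(=O)[C@H](C)CC)c(Br)c(OC(=O)[C@H](C)CC)c1
F2 | step 11 | 3-hydroxy-5-methoxy-2-[(2R)-2-methylbutanoyl]phenyl (2R)-2-methylbutanoate | COc1cc(O)c(C(=O)[C@H](C)CC)c(OC(=O)[C@H](C)CC)c1
F3 | step 11 | (2R)-1-(2,6-dihydroxy-4-methoxyphenyl)-2-methylbutan-1-one | COc1cc(O)c(C(=O)[C@H](C)CC)c(O)c1
F4 | step 6 | 5-methoxy-2-phenyl-8-(trimethylsilyl)-4H-1,3,2-benzodioxaborinin-7-yl trifluoromethanesulfonate | COc1cc(OS(=O)(=O)C(F)(F)F)c([Si](C)(C)C)c2OB(c3ccccc3)OCc12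
F5 | step 6 | 3-hydroxy-4-(hydroxymethyl)-5-methoxy-2-(trimethylsilyl)phenyl trifluoromethanesulfonate | COc1cc(OS(=O)(=O)C(F)(F)F)c([Si](C)(C)C)c(O)c1CO
F6 | step 9 | 4-formyl-3-hydroxy-5-methoxy-2-(trimethylsilyl)phenyl trifluoromethanesulfonate | COc1cc(OS(=O)(=O)C(F)(F)F)c([Si](C)(C)C)c(O)c1C=O
F7 | step 9 | 3-(benzyloxy)-4-formyl-5-methoxy-2-(trimethylsilyl)phenyl trifluoromethanesulfonate | COc1cc(OS(=O)(=O)C(F)(F)F)c([Si](C)(C)C)c(OCc2ccccc2)c1C=O
F8 | step 9 | 3-(benzyloxy)-4-[(6-ethyl-4-hydroxy-5-methyl-2-oxo-2H-pyran-3-yl)methyl]-5-methoxy-2-(trimethylsilyl)phenyl trifluoromethanesulfonate | CCc1oc(=O)c(Cc2c(OC)cc(OS(=O)(=O)C(F)(F)F)c([Si](C)(C)C)c2OCc2ccccc2)c(O)c1C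
F9 | step 10 | 5-methoxy-3-(prop-2-en-1-yloxy)-2-(trimethylsilyl)phenol | COc1cc(O)c([Si](C)(C)C)c(OCC=C)c1
F10 | step 10 | 2-[(dimethylamino)methyl]-3-methoxy-5-(prop-2-en-1-yloxy)-6-(trimethylsilyl)phenol | COc1cc(OCC=C)c([Si](C)(C)C)c(O)c1CN(C)C
F11 | step 10 | 6-ethyl-4-hydroxy-3-{[2-hydroxy-6-methoxy-4-(prop-2-en-1-yloxy)-3-(trimethylsilyl)phenyl]methyl}-5-methyl-2H-pyran-2-one | CCc1oc(=O)c(Cc2c(OC)cc(OCC=C)c([Si](C)(C)C)c2O)c(O)c1C
F12 | step 10 | 4-(benzyloxy)-3-{[2-(benzyloxy)-6-methoxy-4-(prop-2-en-1-yloxy)-3-(trimethylsilyl)phenyl]methyl}-6-ethyl-5-methyl-2H-pyran-2-one | CCc1oc(=O)c(Cc2c(OC)cc(OCC=C)c([Si](C)(C)C)c2OCc2ccccc2)c(OCc2ccccc2)c1C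
F13 | step 10 | 4-(benzyloxy)-3-{[2-(benzyloxy)-4-hydroxy-6-methoxy-3-(trimethylsilyl)phenyl]methyl}-6-ethyl-5-methyl-2H-pyran-2-one | CCc1oc(=O)c(Cc2c(OC)cc(O)c([Si](C)(C)C)c2OCc2ccccc2)c(OCc2ccccc2)c1C
A1 | alternative 1 | 2-({2,4-bis(benzyloxy)-6-methoxy-3-[(2R)-2-methylbutanoyl]phenyl}methyl)propanedioyl dichloride | ClC(=O)C(Cc1c(OC)cc(OCc2ccccc2)c(C(=O)[C@H](C)CC)c1OCc1ccccc1)C(Cl)=O
A2 | alternative 1 | trimethyl(pent-2-en-3-yloxy)silane (either alkene geometry) | CC=C(CC)O[Si](C)(C)C
A3 | alternative 1 | 3-({2,4-bis(benzyloxy)-6-methoxy-3-[(2R)-2-methylbutanoyl]phenyl}methyl)-6-ethyl-4-hydroxy-5-methyl-2H-pyran-2-one | CCc1oc(=O)c(Cc2c(OC)cc(OCc3ccccc3)c(C(=O)[C@H](C)CC)c2OCc2ccccc2)c(O)c1C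
A4 | alternative 2 | 3-(benzyloxy)cyclobut-2-en-1-one | O=C1C=C(OCc2ccccc2)C1
A5 | alternative 2 | 4-(benzyloxy)-6-ethyl-3-(3-methoxyprop-2-yn-1-yl)-5-methyl-2H-pyran-2-one | CCc1oc(=O)c(CC#COC)c(OCc2ccccc2)c1C
A6 | alternative 2 | 4-(benzyloxy)-3-{[4-(benzyloxy)-2-hydroxy-6-methoxyphenyl]methyl}-6-ethyl-5-methyl-2H-pyran-2-one | CCc1oc(=O)c(Cc2c(OC)cc(OCc3ccccc3)cc2O)c(OCc2ccccc2)c1C
A7 | alternative 3 | 6-ethyl-2,2,5-trimethyl-4H-1,3-dioxin-4-one | CCC1=C(C)C(=O)OC(C)(C)O1
A8 | alternative 3 | tert-butyl({7-(benzyloxy)-5-methoxy-8-[(2R)-2-methylbutanoyl]-4H-chromen-2-yl}oxy)dimethylsilane | CC(C)(C)[Si](C)(C)OC1=CCc2c(OC)cc(OCc3ccccc3)c(C(=O)[C@H](C)CC)c2O1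
A9 | alternative 3 | 3-({4-(benzyloxy)-2-hydroxy-6-methoxy-3-[(2R)-2-methylbutanoyl]phenyl}methyl)-6-ethyl-4-hydroxy-5-methyl-2H-pyran-2-one | CCc1oc(=O)c(Cc2c(OC)cc(OCc3ccccc3)c(C(=O)[C@H](C)CC)c2O)c(O)c1C
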